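**Assumption:** the SMILES has no stereocentre or stereo-bond, and the macrocycle is treated as conformationally mobile. Marchantin H is therefore made as an achiral compound and no enantiocontrol is needed. All four starting materials are taken to be catalogue items.

**Ring labels:** A = para-phenylene, B = catechol ring, C = meta-phenylene, D = phenol ring.

## Retrosynthetic overview
1. The target comes from BBr3 cleavage of its tri-O-methyl ether. The saturated A–CH2CH2–B bridge comes from hydrogenating a macrocyclic stilbene.
2. The 18-membered macrocycle is the only ring built. It is closed last at A–CH=CH–B by intramolecular McMurry coupling of a seco-dialdehyde. All four benzene rings are purchased.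
3. The C–CH2CH2–D bridge comes from a Heck coupling of a D-ring bromide with a C-ring styrene. The alkene is then saturated, sparing the aldehydes, before ring closure.
4. Both diaryl ethers come from SNAr of phenols on 4-fluorobenzaldehyde and 2-fluoro-3,4-dimethoxybenzaldehyde.
5. The CHO groups that activate the SNAr steps are the later McMurry partners, so no protecting groups or redox adjustments are needed.

## Route

**Step 1**
Reactants: 1, 5-bromo-2-methoxyphenol; 2, 4-fluorobenzaldehyde
Product: 3, 4-(5-bromo-2-methoxyphenoxy)benzaldehyde (D–O–A fragment)
Conditions: K2CO3 (1.5 equiv), DMF, 120 °C, 12 h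
Reagents that add atoms: none (all heavy atoms come from 1 and 2)
Why: SNAr, in which the para-formyl group activates fluoride towards the phenoxide while the unactivated aryl bromide is inert.

**Step 2**
Reactants: 4, 3-vinylphenol; 5, 2-fluoro-3,4-dimethoxybenzaldehyde
Product: 6, 2-(3-ethenylphenoxy)-3,4-dimethoxybenzaldehyde (C–O–B fragment)
Conditions: K2CO3 (2 equiv), BHT (1 mol %), DMAc, 130 °C, N2, 16–24 h
Reagents that add atoms: none (all heavy atoms come from 4 and 5)
Why: SNAr, in which the ortho-formyl group activates the C–F bond far more than either C–OMe bond, and BHT with dilution suppresses styrene polymerisation.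

**Step 3**
Reactants: 3; 6
Product: 7, 2-[3-[(E)-2-[3-(4-formylphenoxy)-4-methoxyphenyl]ethenyl]phenoxy]-3,4-dimethoxybenzaldehyde (E-stilbene dialdehyde)
Conditions: Pd(OAc)2 (5 mol %), P(o-tol)3 (12 mol %), Et3N (3 equiv), DMF, 110 °C, 16 h
Reagents that add atoms: none
Why: Mizoroki–Heck reaction, in which β-arylation of the styrene gives the E-stilbene, both aldehydes are tolerated, and the alkene geometry is erased in step 4.

**Step 4**
Reactants: 7
Product: 8, 2-[3-[2-[3-(4-formylphenoxy)-4-methoxyphenyl]ethyl]phenoxy]-3,4-dimethoxybenzaldehyde (bibenzyl seco-dialdehyde)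
Conditions: H2 (1 atm), 10 % Pd/C, Ph2S (0.01 equiv), EtOAc, rt
Reagents that add atoms: none (H2 only)
Why: Chemoselective catalytic hydrogenation on sulfide-poisoned Pd/C saturates the alkene but not the aryl aldehydes, and it must precede cyclisation because a rigid E C–D stilbene holds its two meta oxygens at least about 9.3 Å apart by my estimate from idealised planar geometry, more than the roughly 8.6 Å the A–B half can span.

**Step 5**
Reactants: 8
Product: 9, tri-O-methyl-didehydromarchantin H (18-membered macrocycle with A–CH=CH–B, E/Z mixture)
Conditions: TiCl4 (15 equiv), Zn dust (30 equiv), pyridine, THF, reflux; 8 added by syringe pump over 24 h (final about 2 mM); aq K2CO3 quench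
Reagents that add atoms: none
Why: Intramolecular McMurry coupling under pseudo-high dilution deoxygenatively joins the two aryl aldehydes, aryl and methyl ethers are inert to low-valent Ti, and the alkene geometry does not matter.

**Step 6**
Reactants: 9
Product: 10, tri-O-methylmarchantin H
Conditions: H2 (1 atm), 10 % Pd/C, EtOAc/EtOH 1:1, rt
Reagents that add atoms: none (H2 only)
Why: Catalytic hydrogenation converts both stilbene isomers to the same bibenzyl bridge, and no hydrogenolysable group is present.

**Step 7**
Reactants: 10
Product: 11, marchantin H
Conditions: BBr3 (9 equiv), CH2Cl2, −78 °C to rt, 12 h; ice-water quench and mildly acidic work-up under N2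
Reagents that add atoms: none (only H from work-up)
Why: Lewis-acid aryl methyl ether cleavage removes all three O-methyl groups, while the diaryl ether C–O bonds have no sp3 carbon for bromide attack and survive.

## Compound list
1 | 5-bromo-2-methoxyphenol | COc1ccc(Br)cc1O | starting material
2 | 4-fluorobenzaldehyde | O=Cc1ccc(F)cc1 | starting material
3 | 4-(5-bromo-2-methoxyphenoxy)benzaldehyde | COc1ccc(Br)cc1Oc1ccc(C=O)cc1 | intermediate
4 | 3-vinylphenol | C=Cc1cccc(O)c1 | starting material
5 | 2-fluoro-3,4-dimethoxybenzaldehyde | COc1ccc(C=O)c(F)c1OC | starting material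
6 | 2-(3-ethenylphenoxy)-3,4-dimethoxybenzaldehyde | COc1ccc(C=O)c(Oc2cccc(C=C)c2)c1OC | intermediate
7 | (E)-stilbene dialdehyde | COc1ccc(/C=C/c2cccc(Oc3c(C=O)ccc(OC)c3OC)c2)cc1Oc1ccc(C=O)cc1 | intermediate
8 | bibenzyl seco-dialdehyde | COc1ccc(CCc2cccc(Oc3c(C=O)ccc(OC)c3OC)c2)cc1Oc1ccc(C=O)cc1 | intermediate
9 | macrocyclic stilbene, tri-O-methyl-didehydromarchantin H (E/Z mixture, geometry left undefined) | COc1ccc2cc1Oc1ccc(cc1)C=Cc1ccc(OC)c(OC)c1Oc1cccc(c1)CC2 | intermediate
10 | tri-O-methylmarchantin H | COc1ccc2cc1Oc1ccc(cc1)CCc1ccc(OC)c(OC)c1Oc1cccc(c1)CC2 | intermediate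
11 | marchantin H (achiral) | Oc1ccc2cc1Oc1ccc(cc1)CCc1ccc(O)c(O)c1Oc1cccc(c1)CC2 | target

## Summary
Total step count: 7.
Longest linear sequence: 6 (step 1 or 2, then steps 3 to 7).

**Steps most likely to fail, with fallbacks**

1. **Step 5, McMurry macrocyclisation.** The risks are oligomers, pinacol products, and the hindered, electron-rich B-ring aldehyde.
   - Fallback: close the ring by intramolecular Wittig reaction instead.
   - Reduce 3 to the benzylic alcohol with NaBH4 before the Heck step and carry it through steps 3 and 4.
   - Convert ArCH2OH to ArCH2PPh3Br with PPh3·HBr, which leaves the B-ring CHO untouched.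
   - Ring-close with NaOMe in CH2Cl2 at high dilution to rejoin the route at 9.

2. **Step 2, SNAr.** The fluoride is flanked on both sides and deactivated by the para OMe, and the styrene can polymerise at 130 °C.
   - Fallback: reverse the polarity with a room-temperature Chan–Evans–Lam coupling.
   - Couple 2-hydroxy-3,4-dimethoxybenzaldehyde with 3-vinylphenylboronic acid using Cu(OAc)2, pyridine and 4 Å MS in CH2Cl2 under air.
   - This gives 6 directly.

3. **Step 4, alkene hydrogenation in the presence of two ArCHO groups.** The risk is over-reduction or hydrogenolysis of the aldehydes.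
   - Fallback: form the saturated bridge directly and drop steps 3 and 4.
   - Protect 6 as its dimethyl acetal and hydroborate it with 9-BBN.
   - Carry out a B-alkyl Suzuki–Miyaura coupling with 3 using PdCl2(dppf) and K3PO4.
   - Acidic work-up then delivers 8.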